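The starting material in this flask must first leave a solid and then meet a gas, so I rank the times from fastest to slowest and count how many of the slowest fit into the run.

solid substrate 20 mM; gas phase 0.81 mM (held); time 2.0 min

    starting material + dissolved gas → product (k1 = 17 /M/s)
    gas phase ⇌ dissolved gas, rate k2*(csat - [dissolved gas]) (k2 = 2.2 /s, csat = 0.81 mM)
    solid substrate ⇌ starting material, rate k3*(cs3 - [starting material]) while solid is left; crystals form when [starting material] > cs3 (cs3 = 9.4 mM, k3 = 0.088 /s)
    starting material ⇌ dormant form (K4 = 0.90, k4 = 0.035 /s)

- Sunday's: doubling the dissolution coefficient of step 3, all else as stated
- Friday's: doubling the saturation concentration of gas phase, all else as stated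
- Thursday's: doubling the transfer coefficient of step 2, all else as stated
- Saturday's: doubling the solubility in step 3, all else as stated

- solid, in amounts per volume of the solution: solid substrate
- at the start none of the gas is dissolved
- at the start none of the solid substrate is in solution
- run time (flask): 2.0 min

1. amount of product at 2.0 min, in percent of the solid substrate charged
2. the change that raises the amount of product at 2.0 min, in percent of the solid substrate charged most ("none" if none brings more than 2 percentage points) (Sunday's / Friday's / Thursday's / Saturday's / none)
3. amount of product at 2.0 min, in percent of the solid substrate charged, after Friday's

The fastest rung is the gas. Its transfer coefficient of 2.2 /s stands far above the demand of 0.160 /s made by starting material at its solubility, so I expect dissolved gas to stay close to 0.81 mM and starting material to be used up in a pseudo-first-order way. Next comes the exchange with dormant form, whose half-life of 0.156 min is shorter than the 0.403 min that the charge needs at its full dissolving rate into an empty solution, so I treat starting material and dormant form as one pool, of which I reckon 52.6% to be free. Then comes the solid: I book that time as a lag after which the whole charge counts as delivered, which is coarse. The slowest rung is 1.59 min, which I call H, the half-life of the pool against gas at saturation .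

The run therefore holds 1.00 of H after the lag, which gives 50.1% product. Friday's change divides H by two, so I count 2.00 half-lives and get 75.1%. Thursday's leaves my count as it stands, while Sunday's and Saturday's shorten the lag, and so I choose Friday's.

The forecast gives 49% (44% to 54%), then Friday's with 72% (65% to 78%), on the ground that “Doubling csat roughly doubles the pseudo-first-order rate”.

The simulation gives 48.9%, and Friday's is best, with 73.2%, a gain of 24 percentage points.

In this flask at 2.00 min, the half-life of starting material by the step to product reads 0.87 min, longer than the 0.33 min of the forward step to dormant form alone, and starting material at 24.8% stands beside dormant form at 26.4%, the pool for which I counted H as 1.59 min. For the neighbour flask charged with 80 mM, the same count books the whole charge as delivered after a lag of 1.61 min and yields 15.5%, and that flask gives 13.6%, but with solid substrate still at 67.6%.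

Its constants are assumed.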